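The north-west run, charged with twice the substrate of the south-east flask, kept more substrate in percent at 120 s: 67.2% against 62.2%.

| flask | substrate | reagent in the second phase | remark | time | volume of the second phase over the first |
|---|---|---|---|---|---|
| south-east | 0.20 M (fed, over 4.0 s) | 0.26 M | the very flask that is asked about, followed so far |  |  |
| north-west | 0.40 M (fed, over 4.0 s) | 0.26 M | run made earlier |  |  |
| flask | 0.20 M (fed, over 4.0 s) | 0.260 M |  | 5.0 min | 0.25 |

south-east run (percent of the substrate charged)

| time / s | substrate / % | isomer of the product / % | target / % |
|---|---|---|---|
| 15.0 | 90.9 | 1.9 | 8.0 |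
| 30.0 | 83.1 | 4.0 | 12.6 |
| 50.0 | 75.9 | 8.4 | 15.6 |
| 60.0 | 73.1 | 10.7 | 14.8 |
| 80.0 | 69.3 | 16.6 | 15.3 |
| 90.0 | 66.5 | 17.9 | 15.1 |
| 120 | 62.2 | 24.3 | 14.7 |

north-west run (percent of the substrate charged)

| time / min | substrate / % | isomer of the product / % | target / % |
|---|---|---|---|
| 0.417 | 86.1 | 2.1 | 11.2 |
| 0.667 | 81.8 | 5.8 | 13.6 |
| 1.00 | 76.9 | 9.1 | 14.0 |
| 1.33 | 72.1 | 14.6 | 13.3 |
| 2.00 | 67.2 | 21.1 | 12.2 |
| 3.00 | 61.9 | 27.6 | 9.8 |
| 5.00 | 53.8 | 36.1 | 9.2 |

(readings scatter by 0.5 percentage points)

- in the second phase: reagent in the second phase; everything else is in the first
- charges count per volume of the first phase; a concentration in a rate is the amount of a species over the volume of its own phase; every rate counts per litre of the first phase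
- the earlier runs hold the two phases in the same ratio of volumes as the flask asked about

- the species that holds most of what was charged as substrate, at 5.0 min (isomer of the product / target / substrate)
- the largest share itself, whichever of these holds it, in percent of the substrate charged

1. I began with the main step and took the reagent as constant. That is pseudo-first-order, so percentages ignore the charge, and the south-east flask would match the north-west run at 5.0 min, with substrate 53.8%. The gap above contradicts this.

2. So I let each substrate lost spend one reagent, with charges per litre of first phase, and counted as reagent left every form of it not yet spent. I defined the exposure θ: the growth of ln([reagent left]/[substrate]) from its start, divided by the reagent charge minus the substrate charge. I assumed that flasks with equal reagent charge share θ at equal times. At 120 s the south-east readings give 2.19 L mol⁻¹ and the north-west readings 2.18 L mol⁻¹. The north-west run at 5.0 min reads 4.43 L mol⁻¹. Carried to the south-east flask, this leaves substrate 43.1%.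

3. Then I added the change of target into isomer. The isomer's share of the two products at 120 s reads 62.3% south-east and 63.4% north-west, so I assumed that flasks share it at equal times. At 5.0 min it reads 79.7%. My reckoning then puts the isomer at 45.3%, narrowly above my figure for substrate.

4. The forecast chose isomer of the product at 44%: “Isomer probably leads”.

5. The flask gives isomer of the product at 46.3%, substrate 41.5% and target 12.3%.

    reagent in the reaction phase ⇌ reagent in the second phase, rate k1*([reagent in the reaction phase] - [reagent in the second phase]/K1) per volume of the first phase (partition coefficient = 0.810, kL = 0.470 s⁻¹)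
    substrate + reagent in the reaction phase → target (k = 0.0390 L mol⁻¹ s⁻¹)
    reagent in the reaction phase ⇌ dormant form (K = 1.50, k = 0.0160 s⁻¹)
    target ⇌ isomer of the product (K = 6.00, k = 0.0180 s⁻¹)

6. A neighbour flask differs from the asked one in its charge of substrate, 0.80 M, which exceeds the reagent charge, so there reagent is the limiting reagent. With the same θ, 4.43 L mol⁻¹, its substrate comes to 69.6%. With the same share, 79.7%, its isomer comes to 24.2%. That neighbour flask ends with substrate ahead, at 70.8%, and isomer at 24.0%.

Readings and results are simulated with made-up constants; noise was put on by code.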